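## Structural features

- The target is the 6-O-(E)-4-hydroxycinnamate of a daucane diol. A cyclopentane (C1–C5) and a cycloheptene (C1, C5–C10, alkene C8=C9 carrying methyl C14) share the C1–C5 bond in a trans-fused bicyclo[5.3.0]decene.
- Four stereocentres stand in a row: the quaternary C1 (methyl C15), the ring-fusion methine C5, the tertiary carbinol C4 (isopropyl C11–C13) and the esterified secondary carbinol C6. C15 and the C4 hydroxyl lie on one face (β), H5 and the C6 oxygen on the other (α); this is 1R,4R,5S,6S in daucane numbering.
- Fragile groups: the tertiary C4 alcohol, which loses water easily under acid and sits 1,3 to the ester; the trisubstituted C8=C9 alkene (acid, electrophilic oxidants); and the cinnamate, a base-labile ester with an E-configured Michael acceptor and a free phenol.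
- The real difficulty is the cyclopentane: a quaternary carbon next to a ring-fusion methine next to a fully substituted carbinol whose hydroxyl is cis to the angular methyl, all on a trans-fused ring system. In addition, the C6 oxygen sits on a methylene that no neighbouring group activates.
- The key step uses the fact that C1–C15 form an unbranched head-to-tail farnesane chain, C10–C9=C8(C14)–C7–C6–C5=C1(C15)–C2–C3–C4=C11(C12)(C13). Only the C1–C10 and C4–C5 bonds and the C4–O bond are missing, and C8=C9 is the first alkene of that chain left in place.

## Logic of the disconnections

**11 ⇒ 10.** The aryl O–Si bond is cut last. The phenol would compete as nucleophile and acid in any acylation, so it stays masked until the end. The gain is chemoselectivity, not skeleton. The forward step must take silicon off the aryl oxygen without cleaving the cinnamate, dehydrating the tertiary alcohol or isomerising the E alkene.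

**10 ⇒ 5 + 8 (through 9).** The acyl C–O6 bond is cut. This separates the achiral aromatic acid from the terpene diol, so all stereochemical work lies in 5. The forward step must acylate the hindered secondary C6 hydroxyl and leave the tertiary C4 hydroxyl alone; the difference in steric access makes this plausible. It must also activate 8 (as 9) without touching its alkene.

**8 ⇒ 6 (through 7).** Both O–Si bonds of 7 go back to 6; only the silyl ester is cleaved again. The gain is a protected acid in one operation. The demand is selective solvolysis of the silyl ester next to the aryl silyl ether.

**5 ⇒ 4.** The C6–O bond is cut, so 5 is viewed as a C–H oxidation product of 4. C6–O is the only heteroatom bond that a water-terminated terpene cyclisation does not explain. Removing it leaves three stereocentres and the exact product of the cyclisation. The forward step must pick the 6α hydrogen among three allylic positions, several other methylene groups and an alkene; only an enzyme pocket can plausibly do this in one step.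

**4 ⇒ 3.** The C1–C10 and C4–C5 bonds and the C4–O bond are cut together. These are the bonds that turn the farnesane chain into the daucane skeleton. Both rings and all three stereocentres disappear, and 3 is acyclic and achiral. The forward step needs one defined chain fold, a cisoid allyl cation at C8–C10, a 1,2-hydride shift before quenching, and water capture at C4 in preference to proton loss.

**3 ⇒ 2 ⇒ 1.** The C10–O bond to phosphorus is cut back to the chloride 2, and the C10–Cl bond to the C10–OH of 1. An allylic halide is the reliable electrophile for a diphosphate nucleophile. The gain is a cheap commercial alcohol. Both forward steps must proceed by SN2 at C10 without allylic transposition and without loss of the 2E geometry.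

## Other disconnections considered

**Alternative 1:** The cut is the C1–C10 bond, in the sense of a retro-Cope. The seven-membered ring of the silyl enol ether A2 is opened to the cis-divinylcyclopropane A1, where C6, C7 and C8 form the three-membered ring. C6 carries the silyloxy group and the 2-methylcyclopentenyl unit (C5=C1, with the C4 carbinol in place); C8 carries methyl and vinyl (C9=C10). Forward, heating A1 should give the [3,3] shift through the boat transition state: C1–C10 forms, C6–C8 breaks, and the quaternary C1, the C8=C9 alkene and C6 at the ketone oxidation level appear together.
- In favour: a concerted thermal step that needs no catalyst; C1 follows from the cyclopropane configuration through the boat geometry; the ring alkene ends up in the right place.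
- Against: C1 is a fully substituted terminus whose methyl must point towards C7 in the boat, which slows such rearrangements. A1 needs three defined stereocentres (C4, C6, C8) and the cis arrangement, so the stereochemical problem moves into a precursor that is itself hard to make. After the key step, C5 must still be protonated on the α face and C6 reduced to the α alcohol, through a β,γ-unsaturated β-hydroxy ketone prone to alkene migration, retro-aldol cleavage and loss of water.
- Comparison: on structure it builds one ring, one skeletal bond and one stereocentre, against two rings, two bonds and three stereocentres in step 3. On mechanism it is the better of the two, because it is a well-understood pericyclic reaction that needs no undiscovered catalyst. On step economy it is worse: making A1 alone should take more steps than the whole chosen route.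

**Alternative 2:** The cut removes C15 as a methylene. The C1–C15 and C5–C15 bonds of the cyclopropane-fused diol A4 are disconnected to the bicyclic dienediol A3 with a tetrasubstituted C1=C5 alkene; the C5–C15 bond would later be cleaved reductively so that C15 becomes the angular methyl. Forward, the zinc carbenoid from Et2Zn and CH2I2 (Simmons–Smith), bound to the C4 and C6 alkoxides, should add to the alkene face those oxygens occupy.
- In favour: hydroxyl delivery is one of the few reliable ways to put carbon on a hindered tetrasubstituted alkene, and it places C15 cis to the C4 hydroxyl as the target requires. On certainty of stereocontrol at C1 it equals the enzyme template, and on precedent it is the better of the two.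
- Against: the C6 hydroxyl of A4 lies on the β face, epimeric with the C6 oxygen of the target. It would have to be oxidised, the cyclopropyl ketone opened with lithium in liquid ammonia (C5–C15 versus C1–C5 cleavage decided only by orbital overlap), C5 protonated on the α face and C6 reduced 1,3-anti. The C6-bound carbenoid can also reach the homoallylic C8=C9 alkene.
- Comparison: on structure the key step adds one carbon and no ring of the skeleton, and A3 must already contain both rings and C4. On step economy the chosen plan is far ahead, since four redox and cleavage operations follow A4.

**Alternative 3:** The cut is C3–C4. The diol A6 (the same compound as 5) opens to the cycloheptene iodo ketone A5, which carries the 2-iodoethyl group and methyl on C1, the isopropyl ketone on C5 and the free hydroxyl on C6. Forward, SmI2 would reduce the primary iodide, and the organosamarium should add to the ketone held in a chelate with the C6 oxygen (samarium Barbier reaction, 5-exo closure), setting C4.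
- In favour: it reaches 5 directly with the C6 oxygen already in place, so no late C–H oxidation is needed; on this point it is the better of the two. The reagent and reaction type are well precedented, and chelation gives a rationale for the C4 configuration.
- Against: A5 holds three contiguous stereocentres, including the quaternary C1, on a seven-membered ring, so the hardest part is left to the precursor. The β-hydroxy ketone can undergo retro-aldol cleavage or lose water. Ketyl formation (pinacol coupling, simple reduction) competes with iodide reduction. Facial control through a chelate on a flexible cycloheptene is uncertain.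
- Comparison: on structure it closes one ring and sets one stereocentre. On mechanism it equals or betters the chosen plan in precedent. On step economy it is worse, since A5 should need more steps than the entire chosen route.

Key step: step 3

Assumption 1: daucane numbering (C1–C15 as in the target) is used for every compound, including the open chain of 1–3, where C10 is the carbon that bears oxygen.
Assumption 2: 3 is handled as its tris-ammonium salt; the free acid is drawn.
Assumption 3: the synthase of step 3 and the monooxygenase of step 4 are not available off the shelf; they would come from mining Ferula transcriptomes or engineering known daucene- and carotol-forming synthases and P450 enzymes.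

## Route

Step 1
Reactants: 1 (2E,6E)-farnesol
Product: 2 (2E,6E)-farnesyl chloride
Conditions: NCS, Me2S, CH2Cl2, −40 to 0 °C
Reagents that add atoms: N-chlorosuccinimide, O=C1CCC(=O)N1Cl
Why: Corey–Kim chlorination: the chlorosulfonium salt from NCS and Me2S turns the allylic hydroxyl into an alkoxysulfonium leaving group, which chloride displaces at the primary carbon C10 by SN2; under these cold, neutral conditions neither allylic transposition to the tertiary chloride nor loss of the 2E geometry is expected, and no stereocentre is formed.

Step 2
Reactants: 2 (2E,6E)-farnesyl chloride
Product: 3 (2E,6E)-farnesyl diphosphate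
Conditions: (Bu4N)3HP2O7, MeCN, rt; then cation-exchange resin (NH4+ form), aqueous NH4HCO3, cellulose chromatography
Reagents that add atoms: tris(tetrabutylammonium) hydrogen diphosphate, CCCC[N+](CCCC)(CCCC)CCCC.CCCC[N+](CCCC)(CCCC)CCCC.CCCC[N+](CCCC)(CCCC)CCCC.OP(=O)([O-])OP(=O)([O-])[O-]
Why: SN2 displacement of the primary allylic chloride by the diphosphate anion, which is soluble and nucleophilic in acetonitrile as its tetrabutylammonium salt; attack at C10 leaves both E alkenes untouched, and cation exchange gives the water-soluble ammonium salt that a synthase accepts.

Step 3
Reactants: 3 (2E,6E)-farnesyl diphosphate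
Product: 4 (1R,4R,5R)-dauc-8-en-4-ol
Conditions: recombinant dauc-8-en-4-ol synthase (class 1 sesquiterpene synthase), MgCl2, HEPES buffer pH 7.5, dithiothreitol, pentane overlay, 30 °C
Reagents that add atoms: water, O
Why: Proposed new method: no characterised synthase is known to release this C4 alcohol, and the step rests on the reasoning that a class 1 active site which folds 3 as the daucene- and carotol-forming synthases do, but holds water near C4 and offers no base near C5, should give 4; the closest known reaction type is the class 1 terpene synthase cationic polyene cyclisation of farnesyl diphosphate to carotol and daucene. Ionisation of the allylic diphosphate by the divalent magnesium cluster (from MgCl2) and transient return of diphosphate to the tertiary carbon C8 allow rotation about C8–C9, so that the re-formed allyl cation is cisoid and C10 can reach the C5=C1 alkene. The seven-membered ring closes formally 7-endo, most plausibly as a 6-exo attack of that alkene on C10 followed by a 1,2-alkyl shift of C10 from C5 to C1, which leaves the C1–C10 bond and positive charge at C5. The cyclopentane closes by 5-exo-trig attack of the C4=C11 alkene on C5 (C4–C5 bond), a 1,2-hydride shift from C4 to C11 completes the isopropyl group, and bound water quenches the tertiary C4 cation (C4–O bond). C1 is set by the face of the (E)-C5=C1 alkene that the enzyme presents to C10, C5 by the anti addition of C10 and C4 across that alkene, which turns its E geometry into the trans ring fusion, and C4 by water entering on the C15 face, presumably anti to the migrating hydride. The step needs cyclisation to outrun hydrolysis of 3, a single chain fold for the absolute configuration, and water capture at C4 in preference to proton loss (daucene) or capture at C11 or C5 (carotol). The substrate secures the constitution, because its three trisubstituted alkenes sit at the 1,5-distances that let each closure give a tertiary or allylic cation, and its 2E,6E geometry fixes the relation of C1 to C5; everything else rests on the active-site contour.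

Step 4
Reactants: 4 (1R,4R,5R)-dauc-8-en-4-ol
Product: 5 (1R,4R,5S,6S)-dauc-8-ene-4,6-diol
Conditions: recombinant P450 C6α-hydroxylase with its reductase, O2 (air), NADP+ (cat.), Na2HPO3, phosphite dehydrogenase, potassium phosphate buffer pH 7.5, 25 °C
Reagents that add atoms: dioxygen, O=O
Why: Proposed new method: no monooxygenase is known for this substrate, and the reasoning is that a P450 ferryl-oxo species, held over the α face of C6 by a pocket that binds the C4 hydroxyl, abstracts the 6α hydrogen and returns hydroxyl to the same face by oxygen rebound, so that C6–O forms with retention and the enzyme sets the new stereocentre and protects the allylic positions and the C8=C9 alkene; the closest known reaction type is P450-catalysed hydroxylation of non-activated methylene groups of sesquiterpenoids by plant CYP71-clan enzymes and evolved P450 BM3 variants.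

Step 5
Reactants: 6 (E)-4-hydroxycinnamic acid
Product: 8 (E)-3-[4-(tert-butyldimethylsilyloxy)phenyl]prop-2-enoic acid, via bis-silylated coumarate 7 (not isolated)
Conditions: TBSCl, imidazole, DMF, rt; then AcOH–THF–H2O, rt
Reagents that add atoms: tert-butyldimethylsilyl chloride, CC(C)(C)[Si](C)(C)Cl
Why: Imidazole-promoted silylation of the phenol and the carboxylic acid, then selective solvolysis of the far more labile silyl ester; the aryl silyl ether survives the mild aqueous acid, the E alkene is not touched and no stereocentre is involved.

Step 6
Reactants: 5 (1R,4R,5S,6S)-dauc-8-ene-4,6-diol; 8 (E)-3-[4-(tert-butyldimethylsilyloxy)phenyl]prop-2-enoic acid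
Product: 10 (1R,4R,5S,6S)-4-hydroxydauc-8-en-6-yl (E)-3-[4-(tert-butyldimethylsilyloxy)phenyl]prop-2-enoate, via Yamaguchi mixed anhydride 9 (not isolated)
Conditions: 8, 2,4,6-trichlorobenzoyl chloride, Et3N, THF, rt; then 5, DMAP, toluene, rt to 40 °C, dark
Reagents that add atoms: none
Why: Yamaguchi esterification: DMAP attacks 9 at the unhindered cinnamoyl carbonyl and the acylpyridinium ion acylates the secondary C6 hydroxyl, while the tertiary C4 hydroxyl, flanked by isopropyl and the ring fusion, is too hindered to react; C6 keeps its configuration because the C6–O bond is not broken, and the E alkene is preserved under these non-nucleophilic conditions.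

Step 7
Reactants: 10 (1R,4R,5S,6S)-4-hydroxydauc-8-en-6-yl (E)-3-[4-(tert-butyldimethylsilyloxy)phenyl]prop-2-enoate
Product: 11 (1R,4R,5S,6S)-4-hydroxydauc-8-en-6-yl (E)-3-(4-hydroxyphenyl)prop-2-enoate
Conditions: TBAF, AcOH, THF, 0 °C
Reagents that add atoms: none
Why: Fluoride-induced cleavage of the aryl silyl ether (strong Si–F bond, good phenoxide leaving group); acetic acid buffers the phenoxide and any alkoxide, so that the cinnamate is neither cleaved nor transferred to the C4 hydroxyl and the tertiary alcohol does not eliminate; no stereocentre is touched.

## Compound list

1 | (2E,6E)-farnesol | CC(C)=CCC/C(C)=C/CC/C(C)=C/CO | starting material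
2 | (2E,6E)-farnesyl chloride | CC(C)=CCC/C(C)=C/CC/C(C)=C/CCl | intermediate
3 | (2E,6E)-farnesyl diphosphate (free acid drawn, handled as tris-ammonium salt) | CC(C)=CCC/C(C)=C/CC/C(C)=C/COP(=O)(O)OP(=O)(O)O | intermediate
4 | (1R,4R,5R)-dauc-8-en-4-ol (trans-fused; 1β-methyl, 4β-hydroxyl, 5α-H) | CC1=CC[C@@]2(C)CC[C@@](O)(C(C)C)[C@@H]2CC1 | intermediate
5 | (1R,4R,5S,6S)-dauc-8-ene-4,6-diol (4β,6α-diol) | CC1=CC[C@@]2(C)CC[C@@](O)(C(C)C)[C@@H]2[C@@H](O)C1 | intermediate
6 | (E)-4-hydroxycinnamic acid | O=C(O)/C=C/c1ccc(O)cc1 | starting material
7 | tert-butyldimethylsilyl (E)-3-[4-(tert-butyldimethylsilyloxy)phenyl]prop-2-enoate | CC(C)(C)[Si](C)(C)Oc1ccc(/C=C/C(=O)O[Si](C)(C)C(C)(C)C)cc1 | intermediate (not isolated)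
8 | (E)-3-[4-(tert-butyldimethylsilyloxy)phenyl]prop-2-enoic acid | CC(C)(C)[Si](C)(C)Oc1ccc(/C=C/C(=O)O)cc1 | intermediate
9 | mixed anhydride of 8 with 2,4,6-trichlorobenzoic acid | CC(C)(C)[Si](C)(C)Oc1ccc(/C=C/C(=O)OC(=O)c2c(Cl)cc(Cl)cc2Cl)cc1 | intermediate (not isolated)
10 | (1R,4R,5S,6S)-4-hydroxydauc-8-en-6-yl (E)-3-[4-(tert-butyldimethylsilyloxy)phenyl]prop-2-enoate | CC1=CC[C@@]2(C)CC[C@@](O)(C(C)C)[C@@H]2[C@@H](OC(=O)/C=C/c2ccc(O[Si](C)(C)C(C)(C)C)cc2)C1 | intermediate
11 | (1R,4R,5S,6S)-4-hydroxydauc-8-en-6-yl (E)-3-(4-hydroxyphenyl)prop-2-enoate | CC1=CC[C@@]2(C)CC[C@@](O)(C(C)C)[C@@H]2[C@@H](OC(=O)/C=C/c2ccc(O)cc2)C1 | target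

## Step count and risks

Total step count: 7. Longest linear sequence: 6 steps (steps 1, 2, 3, 4, 6, 7).

**Step 3 (key step; marked as a new method).**
- Most likely failure: the cation cascade derails or no enzyme with this product profile is found. Proton loss from the C4 cation (daucene) or water capture at C11 or C5 then gives hydrocarbons and isomeric alcohols, because these exits are the known ones for this fold and only the position of one water molecule separates them.
- Fallback (known chemistry; sets out from 3, returns at 5, leaves out 4 and step 4):
  - 3 would be cyclised with a characterised daucene-forming class 1 synthase of the 1R series (MgCl2, buffer) to (1R)-dauca-4,8-diene F1, which keeps only C1 as a stereocentre.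
  - Dye-sensitised photo-oxygenation (O2, rose bengal, light, 0 °C) should add singlet oxygen to the electron-rich tetrasubstituted C4=C5 alkene in a Schenck ene reaction. Abstraction of H6, geminal to the bulky quaternary C1, would give 4-hydroperoxydauca-5,8-diene F2 (either C4 epimer), reduced by PPh3 to dauca-5,8-dien-4-ol F3.
  - Babler–Dauben oxidative transposition with pyridinium chlorochromate, C5H5NH[CrO3Cl], would move the oxygen to C6 and give dauca-4,8-dien-6-one F4, in which C4 is trigonal again.
  - Reagent-controlled CBS reduction (the oxazaborolidine enantiomer that delivers hydride to the α face, catecholborane) should give dauca-4,8-dien-6β-ol F5. VO(acac)2 with tert-butyl hydroperoxide would epoxidise the allylic alkene syn to that hydroxyl to give 4β,5β-epoxydauc-8-en-6β-ol F6. Dess–Martin oxidation would give 4β,5β-epoxydauc-8-en-6-one F7.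
  - SmI2 (THF–MeOH, −90 °C) should cleave the C5–O bond α to the ketone. Protonation of the samarium enolate on the α face, away from C15 and the C4 alkoxide, would give 4β-hydroxydauc-8-en-6-one F8 with the trans ring fusion.
  - Evans–Saksena reduction with Me4NBH(OAc)3, with hydride delivered from the C4 hydroxyl, should give the 6α-alcohol 5.
  - This fallback uses the enzyme only for the ring system and C1 and builds C4, C5 and C6 chemically. Its own weak points are alkene migration in the β,γ-unsaturated ketones F4, F7 and F8 and loss of water from F8.

**Step 4 (marked as a new method).**
- Most likely failure: poor site selectivity or no turnover. Oxidation at the allylic positions C7, C10 and C14 or epoxidation of C8=C9 is intrinsically easier than hydroxylation of the non-activated C6 methylene.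
- Fallback (known chemistry; sets out from 4, returns at 5):
  - 4 would be dehydrated through dauc-8-en-4-yl phosphorodichloridate F9 (POCl3, pyridine, 0 °C to rt). Anti-periplanar loss of H5 should give the tetrasubstituted alkene (1R)-dauca-4,8-diene F1.
  - From F1, the sequence through F2, F3, F4, F5, F6, F7 and F8 described under step 3 leads to 5.
  - This gives up the C4 and C5 centres the cyclase had set and rebuilds them chemically. Its weak point is the regiochemistry of the elimination, since isopropylidene and C3=C4 isomers can form.

**Step 6.**
- Most likely failure: incomplete acyl transfer to the hindered C6 hydroxyl, which is flanked by the ring fusion and the tertiary carbinol. Forcing the reaction invites attack at the wrong carbonyl of 9 or loss of water from C4.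
- Fallback (sets out from 5, returns at 11, leaves out 6–10):
  - Heating 5 with Meldrum's acid (toluene, 90 °C) should acylate only the secondary hydroxyl and give (1R,4R,5S,6S)-4-hydroxydauc-8-en-6-yl hydrogen malonate F10.
  - Knoevenagel–Doebner condensation of F10 with 4-hydroxybenzaldehyde (pyridine, piperidine cat., 60 °C) would build the E-cinnamate on the terpene with loss of CO2 and water, giving 11 directly. No protecting group and no hindered cinnamoyl transfer is needed.

Further compounds
F1 | step 3 | (1R)-dauca-4,8-diene (daucene) | CC1=CC[C@@]2(C)CCC(C(C)C)=C2CC1
F2 | step 3 | 4-hydroperoxydauca-5,8-diene (C4 epimers) | CC1=CC[C@@]2(C)CCC(OO)(C(C)C)C2=CC1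
F3 | step 3 | dauca-5,8-dien-4-ol (C4 epimers) | CC1=CC[C@@]2(C)CCC(O)(C(C)C)C2=CC1
F4 | step 3 | dauca-4,8-dien-6-one | CC1=CC[C@@]2(C)CCC(C(C)C)=C2C(=O)C1
F5 | step 3 | dauca-4,8-dien-6β-ol | CC1=CC[C@@]2(C)CCC(C(C)C)=C2[C@H](O)C1
F6 | step 3 | 4β,5β-epoxydauc-8-en-6β-ol | CC1=CC[C@@]2(C)CC[C@]3(C(C)C)O[C@]23[C@H](O)C1
F7 | step 3 | 4β,5β-epoxydauc-8-en-6-one | CC1=CC[C@@]2(C)CC[C@]3(C(C)C)O[C@]23C(=O)C1
F8 | step 3 | 4β-hydroxydauc-8-en-6-one (5α-H) | CC1=CC[C@@]2(C)CC[C@@](O)(C(C)C)[C@@H]2C(=O)C1
F9 | step 4 | dauc-8-en-4-yl phosphorodichloridate | CC1=CC[C@@]2(C)CC[C@@](OP(=O)(Cl)Cl)(C(C)C)[C@@H]2CC1
F10 | step 6 | (1R,4R,5S,6S)-4-hydroxydauc-8-en-6-yl hydrogen malonate | CC1=CC[C@@]2(C)CC[C@@](O)(C(C)C)[C@@H]2[C@@H](OC(=O)CC(=O)O)C1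
A1 | alternative 1 | cis-divinylcyclopropane: 1-silyloxy-1-(5-hydroxy-5-isopropyl-2-methylcyclopent-1-enyl)-2-methyl-2-vinylcyclopropane | C=C[C@@]1(C)C[C@@]1(O[Si](C)(C)C(C)(C)C)C2=C(C)CC[C@@]2(O)C(C)C
A2 | alternative 1 | bicyclic C5=C6 silyl enol ether with C8=C9 alkene | CC1=CC[C@@]2(C)CC[C@@](O)(C(C)C)C2=C(O[Si](C)(C)C(C)(C)C)C1
A3 | alternative 2 | 15-nor-dauca-1(5),8-diene-4β,6β-diol | CC1=CCC2=C([C@H](O)C1)[C@](O)(C(C)C)CC2
A4 | alternative 2 | cyclopropane-fused (C1–C15–C5) 4β,6β-diol | CC1=CC[C@]23C[C@@]2([C@H](O)C1)[C@](O)(C(C)C)CC3
A5 | alternative 3 | cycloheptene iodo ketone (C1: methyl and 2-iodoethyl; C5: 2-methylpropanoyl; C6: hydroxyl) | CC1=CC[C@@](C)(CCI)[C@H](C(=O)C(C)C)[C@@H](O)C1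
A6 | alternative 3 | dauc-8-ene-4β,6α-diol (identical with 5) | CC1=CC[C@@]2(C)CC[C@@](O)(C(C)C)[C@@H]2[C@@H](O)C1
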